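The route rests on disconnecting the bond between C5, the carbinol carbon remote from the arene, and C6, the first CH2 of the nonyl chain (C1 is benzylic). The key step is a three-component, palladium-catalysed enantioselective conjunctive coupling. A nonyl(vinyl)boron ate complex, made in the flask from nonylmagnesium bromide and vinylboronic pinacol ester, meets the enol triflate of O-benzylzingerone. A 1,2-shift of nonyl from boron to carbon forges C5–C6 and the C5 stereocenter, while C3–C4 is joined in the same operation. The step exploits the acyclic O–C5–C4–C3–O 1,3-dioxygenated unit: C5–B becomes C5–OH, the C3 methylidene is a masked ketone, and the C5 hydroxyl later steers a syn reduction at C3.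

Key step: step 3

Assumption: MandyPhos is the C2-symmetric ferrocene-1,1'-diyl bis(diarylphosphine) ligand with two α-(dimethylamino)benzyl arms. Its (Rp,Rp) antipode is taken to deliver the 5R boronate with an alkyl migrating group; if the sense of induction is the reverse, the (Sp,Sp) ligand is used with no other change.

Step 1
Reactants: 1 zingerone, 4-(4-hydroxy-3-methoxyphenyl)butan-2-one
Product: 2 4-[4-(benzyloxy)-3-methoxyphenyl]butan-2-one
Conditions: BnBr, K2CO3, DMF, rt
Reagents that add atoms: benzyl bromide, BrCc1ccccc1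
Why: Williamson ether synthesis, in which K2CO3 deprotonates only the phenol and the phenoxide displaces bromide, masking the phenol for the base, oxidant and ozone used later.

Step 2
Reactants: 2 4-[4-(benzyloxy)-3-methoxyphenyl]butan-2-one
Product: 3 4-[4-(benzyloxy)-3-methoxyphenyl]but-1-en-2-yl trifluoromethanesulfonate
Conditions: LiN(iPr)2, THF, −78 °C (ketone added to the base); then Comins' reagent, −78 → 0 °C
Reagents that add atoms: Comins' reagent, N-(5-chloropyridin-2-yl)bis(trifluoromethanesulfonimide), O=S(=O)(N(c1ccc(Cl)cn1)S(=O)(=O)C(F)(F)F)C(F)(F)F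
Why: Kinetic deprotonation by the hindered amide at −78 °C should take the CH3 protons rather than the C2 methylene, and O-sulfonylation of the lithium enolate (enol triflate formation) fixes this as the 2-triflyloxy-1-alkene.

Step 3
Reactants: 3 4-[4-(benzyloxy)-3-methoxyphenyl]but-1-en-2-yl trifluoromethanesulfonate, 4 vinylboronic acid pinacol ester, 5 nonylmagnesium bromide
Product: 8 (R)-1-[4-(benzyloxy)-3-methoxyphenyl]-3-methylidenetetradecan-5-ol, via vinyl(nonyl)boronate ate complex 6 (not isolated), via secondary pinacol boronate 7 (not isolated)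
Conditions: 4 + 5, THF, 0 °C → rt; NaOTf; then 3, Pd(OAc)2 (2 mol %), (Rp,Rp)-MandyPhos (2.4 mol %), THF, 60 °C; then 3 M NaOH, 30 % H2O2, 0 °C → rt
Reagents that add atoms: hydrogen peroxide, OO
Why: The Grignard reagent adds to boron to give the four-coordinate ate complex 6; zerovalent palladium inserts into the C–O bond of the triflate, the cationic alkenyl complex of divalent palladium π-binds the vinyl group, and this triggers a 1,2-metallate shift in which nonyl migrates from boron to the boron-bearing carbon (forming C5–C6) anti to the metal while palladium bonds to the terminal carbon, after which reductive elimination forms C3–C4. The closest known reaction type is the palladium-catalysed enantioselective conjunctive cross-coupling of vinylboron ate complexes with alkenyl triflates, here in its Grignard variant with NaOTf as halide scavenger. No ring is closed. The new stereocenter C5 is set by the chiral bisphosphine on palladium, which selects one enantiotopic face of the bound vinyl group, and the stereoretentive oxidation of the C–B bond carries it into the 5R alcohol. The step needs the metallate shift to outrun direct Suzuki-type transfer of vinyl or nonyl, and needs nonyl rather than a pinacolate oxygen to migrate; the wide-bite-angle ligand, the non-coordinating triflate counter-ion and the tetra-coordinate pinacol boronate should secure this. The benzyl ether, the methoxy group and the unactivated 1,1-disubstituted alkene of the product are inert to the catalyst and to basic peroxide.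

Step 4
Reactants: 8 (R)-1-[4-(benzyloxy)-3-methoxyphenyl]-3-methylidenetetradecan-5-ol
Product: 10 (R)-1-[4-(benzyloxy)-3-methoxyphenyl]-5-hydroxytetradecan-3-one, via secondary ozonide 9 (not isolated)
Conditions: O3, CH2Cl2, −78 °C (stopped at first excess, N2 purge); then PPh3, −78 °C → rt
Reagents that add atoms: ozone, [O-][O+]=O
Why: Ozonolysis, in which the 1,1-disubstituted alkene should react far faster than the dialkoxyarene at −78 °C, and neutral phosphine reduction of the ozonide should release the β-hydroxy ketone without touching C5 or causing dehydration.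

Step 5
Reactants: 10 (R)-1-[4-(benzyloxy)-3-methoxyphenyl]-5-hydroxytetradecan-3-one
Product: 12 (3S,5R)-1-[4-(benzyloxy)-3-methoxyphenyl]tetradecane-3,5-diol, via diethylboron chelate 11 (not isolated)
Conditions: Et2BOMe, THF/MeOH (4:1), −78 °C; then NaBH4, −78 °C; then H2O2, pH 7 buffer, MeOH, 0 °C
Reagents that add atoms: none
Why: Narasaka–Prasad reduction, in which the C5 borinate chelates the ketone in a six-membered half-chair and external hydride attacks axially, so that C5 should set C3 as S in the 1,3-syn diol.

Step 6
Reactants: 12 (3S,5R)-1-[4-(benzyloxy)-3-methoxyphenyl]tetradecane-3,5-diol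
Product: 13 (3S,5R)-1-(4-hydroxy-3-methoxyphenyl)tetradecane-3,5-diol
Conditions: H2 (1 atm), Pd/C (10 wt % Pd), EtOAc/MeOH, rt
Reagents that add atoms: none
Why: Catalytic hydrogenolysis of the benzyl aryl ether should free the phenol, since the molecule holds no other reducible group and the secondary carbinols are not benzylic.

Compound list
1 | zingerone, 4-(4-hydroxy-3-methoxyphenyl)butan-2-one | CC(=O)CCc1ccc(O)c(OC)c1 | starting material
2 | 4-[4-(benzyloxy)-3-methoxyphenyl]butan-2-one | CC(=O)CCc1ccc(OCc2ccccc2)c(OC)c1 | intermediate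
3 | 4-[4-(benzyloxy)-3-methoxyphenyl]but-1-en-2-yl trifluoromethanesulfonate | C=C(OS(=O)(=O)C(F)(F)F)CCc1ccc(OCc2ccccc2)c(OC)c1 | intermediate
4 | vinylboronic acid pinacol ester, 2-ethenyl-4,4,5,5-tetramethyl-1,3,2-dioxaborolane | C=CB1OC(C)(C)C(C)(C)O1 | starting material
5 | nonylmagnesium bromide | CCCCCCCCC[Mg]Br | starting material
6 | bromomagnesium 2-ethenyl-4,4,5,5-tetramethyl-2-nonyl-1,3,2-dioxaborolan-2-uide (vinyl(nonyl)boronate ate complex) | CCCCCCCCC[B-]1(C=C)OC(C)(C)C(C)(C)O1.[Mg+]Br | intermediate
7 | (R)-2-{1-[4-(benzyloxy)-3-methoxyphenyl]-3-methylidenetetradecan-5-yl}-4,4,5,5-tetramethyl-1,3,2-dioxaborolane | CCCCCCCCC[C@@H](B1OC(C)(C)C(C)(C)O1)CC(=C)CCc1ccc(OCc2ccccc2)c(OC)c1 | intermediate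
8 | (R)-1-[4-(benzyloxy)-3-methoxyphenyl]-3-methylidenetetradecan-5-ol | CCCCCCCCC[C@@H](O)CC(=C)CCc1ccc(OCc2ccccc2)c(OC)c1 | intermediate
9 | 3-{2-[4-(benzyloxy)-3-methoxyphenyl]ethyl}-3-[(R)-2-hydroxyundecyl]-1,2,4-trioxolane (secondary ozonide, both epimers at the ring carbon) | CCCCCCCCC[C@@H](O)CC1(CCc2ccc(OCc3ccccc3)c(OC)c2)OCOO1 | intermediate
10 | (R)-1-[4-(benzyloxy)-3-methoxyphenyl]-5-hydroxytetradecan-3-one | CCCCCCCCC[C@@H](O)CC(=O)CCc1ccc(OCc2ccccc2)c(OC)c1 | intermediate
11 | (R)-1-[4-(benzyloxy)-3-methoxyphenyl]-3-oxotetradecan-5-yl diethylborinate (boron chelated by the ketone oxygen) | CCCCCCCCC[C@@H](OB(CC)CC)CC(=O)CCc1ccc(OCc2ccccc2)c(OC)c1 | intermediate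
12 | (3S,5R)-1-[4-(benzyloxy)-3-methoxyphenyl]tetradecane-3,5-diol | CCCCCCCCC[C@@H](O)C[C@@H](O)CCc1ccc(OCc2ccccc2)c(OC)c1 | intermediate
13 | (3S,5R)-1-(4-hydroxy-3-methoxyphenyl)tetradecane-3,5-diol | CCCCCCCCC[C@@H](O)C[C@@H](O)CCc1ccc(O)c(OC)c1 | target

Total step count: 6. Longest linear sequence: 6 steps (1 → 13); 4 and 5 enter at step 3.

Steps most likely to fail

Step 3. The metallate shift may lose out to direct Suzuki-type transfer of vinyl or nonyl, residual bromide may slow the cationic palladium, and facial selection may be weaker with a 2-alkyl alkenyl triflate. The fallback sets out from 2 and comes back at 12, still forming C5–C6 with 5 but at the ketone oxidation level. Compound 2 would be C-acylated at the methyl group (NaH, dimethyl carbonate, THF, reflux) to methyl 5-[4-(benzyloxy)-3-methoxyphenyl]-3-oxopentanoate F1. A Noyori hydrogenation (H2, RuCl2[(S)-BINAP], MeOH) should reduce it to methyl (S)-5-[4-(benzyloxy)-3-methoxyphenyl]-3-hydroxypentanoate F2. Aminolysis (MeNHOMe·HCl, iPrMgCl, THF, −20 °C) should give (S)-5-[4-(benzyloxy)-3-methoxyphenyl]-3-hydroxy-N-methoxy-N-methylpentanamide F3. Excess nonylmagnesium bromide 5 should then add once to give (S)-1-[4-(benzyloxy)-3-methoxyphenyl]-3-hydroxytetradecan-5-one F4. The conditions of step 5 applied to F4 should set C5 syn to C3 and deliver 12.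

Step 2. Deprotonation at the C2 methylene may compete with the methyl group and give regioisomeric enol triflates, and the triflate may hydrolyse during purification. The fallback sets out from 2 and comes back at 8. Condensation of 2 with 2,4,6-triisopropylbenzenesulfonyl hydrazide should give the 2,4,6-triisopropylbenzenesulfonylhydrazone of 2 F5. A Shapiro reaction (n-BuLi, 2.1 equiv, THF, −78 → 0 °C) should place lithium on the former carbonyl carbon with the double bond towards the methyl side, and 1,2-dibromoethane should trap it as 4-[4-(benzyloxy)-3-methoxyphenyl]-2-bromobut-1-ene F6. F6 would replace 3 as the electrophile of step 3, with extra NaOTf to sequester bromide, to give 8.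

Step 4. Ozone may over-oxidise the electron-rich dialkoxyarene or the benzylic ether position, and the β-hydroxy ketone may dehydrate or undergo retro-aldol cleavage during work-up. The fallback sets out from 8 and comes back at 10. Dihydroxylation (OsO4 cat., N-methylmorpholine N-oxide, acetone/H2O) should give (5R)-1-[4-(benzyloxy)-3-methoxyphenyl]-3-(hydroxymethyl)tetradecane-3,5-diol F7 as both C3 epimers. Glycol cleavage (NaIO4, THF/pH 7 buffer) should cut only the 1,2-diol and give 10.

Further compounds
F1 | step 3 | methyl 5-[4-(benzyloxy)-3-methoxyphenyl]-3-oxopentanoate | COC(=O)CC(=O)CCc1ccc(OCc2ccccc2)c(OC)c1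
F2 | step 3 | methyl (S)-5-[4-(benzyloxy)-3-methoxyphenyl]-3-hydroxypentanoate | COC(=O)C[C@@H](O)CCc1ccc(OCc2ccccc2)c(OC)c1
F3 | step 3 | (S)-5-[4-(benzyloxy)-3-methoxyphenyl]-3-hydroxy-N-methoxy-N-methylpentanamide | CON(C)C(=O)C[C@@H](O)CCc1ccc(OCc2ccccc2)c(OC)c1
F4 | step 3 | (S)-1-[4-(benzyloxy)-3-methoxyphenyl]-3-hydroxytetradecan-5-one | CCCCCCCCCC(=O)C[C@@H](O)CCc1ccc(OCc2ccccc2)c(OC)c1
F5 | step 2 | 2,4,6-triisopropylbenzenesulfonylhydrazone of 2 | CC(CCc1ccc(OCc2ccccc2)c(OC)c1)=NNS(=O)(=O)c1c(C(C)C)cc(C(C)C)cc1C(C)C
F6 | step 2 | 4-[4-(benzyloxy)-3-methoxyphenyl]-2-bromobut-1-ene | C=C(Br)CCc1ccc(OCc2ccccc2)c(OC)c1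
F7 | step 4 | (5R)-1-[4-(benzyloxy)-3-methoxyphenyl]-3-(hydroxymethyl)tetradecane-3,5-diol | CCCCCCCCC[C@@H](O)CC(O)(CO)CCc1ccc(OCc2ccccc2)c(OC)c1
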